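## Retrosynthetic overview
1. Last bond, C8–C9: Negishi sp2–sp3 coupling of an enantiopure bromoalkenyl-1,2-dioxane acid with an (S)-2-ethylhex-3-enylzinc reagent. This keeps the easily reduced C11=C12 alkene out of the ring-forming step.
2. Only ring (1,2-dioxane): both C–O bonds form at once by singlet-oxygen [4+2] cycloaddition to an acyclic (3E,5E)-diene, followed by syn reduction of the 4,5-alkene, as in the proposed biogenesis. Diene geometry sets C3/C6 and the reduction sets C4.
3. The alkenyl bromide deactivates the third alkene towards O2 and diimide, and later serves as the coupling handle.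
4. The bromotriene comes from but-1-yne (used three times) and one Reformatsky reagent, linked through two units of (E)-2-bromo-1-iodobut-1-ene.
5. C10 comes from organocatalytic α-alkenylation of butanal. The absolute configuration of the ring comes from a lipase hydrolysis that also frees the acid.

Assumption: the lipase in the resolution step hydrolyses the (3S,4S,6S)-enantiomer of the racemic dioxane ester faster. The sense is checked by comparing the optical rotation of the final acid with that of the natural product.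

## Route

Step 1
Reactants: 1 but-1-yne
Product: 2 (E)-2-bromo-1-iodobut-1-ene
Conditions: IBr (1.0 equiv), CH2Cl2, −78 → 0 °C, dark
Reagents that add atoms: iodine monobromide, BrI
Why: Electrophilic iodobromination (anti addition): bromide opens the bridged iodonium ion at the substituted carbon from the opposite side, giving the Markovnikov E-dihalide with two halogens of different coupling reactivity.

Step 2
Reactants: 2 (E)-2-bromo-1-iodobut-1-ene; 3 methyl bromoacetate
Product: 5 methyl (E)-4-bromohex-3-enoate, via Reformatsky reagent 4 (not isolated)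
Conditions: 3, Zn dust (TMSCl-activated), THF, 40 °C, solution decanted from Zn; then 2, Pd(PPh3)4 (3 mol%), THF/DMPU, 25 °C
Reagents that add atoms: none
Why: Negishi-type cross-coupling of a Reformatsky reagent: zerovalent palladium inserts into the weaker, unhindered C–I bond and leaves C–Br alone, the geometry is retained, and syn β-bromide elimination cannot occur because Pd and Br stand trans.

Step 3
Reactants: 5 methyl (E)-4-bromohex-3-enoate; 1 but-1-yne
Product: 6 methyl (E)-4-ethyloct-3-en-5-ynoate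
Conditions: PdCl2(PPh3)2 (3 mol%), CuI (5 mol%), Et3N, THF, sealed tube, 40 °C
Reagents that add atoms: none
Why: Sonogashira coupling at the alkenyl bromide goes with retention, so the alkynyl carbon stays trans to CH2CO2Me (3E), and the mild amine base leaves the β,γ-double bond in place.

Step 4
Reactants: 6 methyl (E)-4-ethyloct-3-en-5-ynoate; 2 (E)-2-bromo-1-iodobut-1-ene
Product: 9 methyl (3E,5E,7E)-8-bromo-4,6-diethyldeca-3,5,7-trienoate, via alkenylzirconocene 7 (not isolated), via alkenylzinc chloride 8 (not isolated)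
Conditions: Cp2Zr(H)Cl (1.2 equiv), THF, 23 °C, dark; ZnCl2 (1.2 equiv); 2 (1.1 equiv), Pd(PPh3)4 (5 mol%), 23 °C
Reagents that add atoms: none
Why: Syn hydrozirconation puts Zr on the alkyne carbon next to ethyl, away from the branched alkenyl end, and the zinc-assisted Negishi alkenyl–alkenyl coupling at the C–I bond of a second unit of 2 retains all geometries, fixing 5E (ethyl inside, chain outside) and 7E.

Step 5
Reactants: 9 methyl (3E,5E,7E)-8-bromo-4,6-diethyldeca-3,5,7-trienoate
Product: 11 racemic methyl 2-[(3S*,4S*,6S*)-6-[(E)-2-bromobut-1-enyl]-4,6-diethyl-1,2-dioxan-3-yl]acetate, via dihydrodioxine 10 (not isolated)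
Conditions: O2, tetraphenylporphyrin (0.5 mol%), CH2Cl2, −20 °C, visible light (>500 nm); then KO2CN=NCO2K (excess, in portions), AcOH, MeOH/CH2Cl2, 0 → 23 °C
Reagents that add atoms: dioxygen, O=O
Why: Biomimetic singlet-oxygen [4+2] cycloaddition then diimide reduction: O2 adds suprafacially to the s-cis C3–C6 diene (the bromoalkene is too electron-poor and hindered to take part), so the two outside groups of the E,E-diene (CH2CO2Me and bromobutenyl) end up cis at C3 and C6, and diimide then delivers two H atoms syn from the face carrying only H-3 and the C6 ethyl group, which places the C4 ethyl cis to both chains while the bromoalkene and the O–O bond stay intact.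

Step 6
Reactants: 11 racemic methyl 2-[(3S*,4S*,6S*)-6-[(E)-2-bromobut-1-enyl]-4,6-diethyl-1,2-dioxan-3-yl]acetate
Product: 12 2-[(3S,4S,6S)-6-[(E)-2-bromobut-1-enyl]-4,6-diethyl-1,2-dioxan-3-yl]acetic acid
Conditions: Burkholderia cepacia lipase, phosphate buffer pH 7.2/MTBE, 30 °C, stopped at ca. 45% conversion; extraction at pH 8, then acidification
Reagents that add atoms: water, O
Why: Enzymatic kinetic resolution (enantioselective ester hydrolysis): C3 lies β to the ester carbonyl inside the acyl pocket, so one enantiomer reacts much faster, the acid is separated from the unreacted enantiomeric ester by base extraction, and the same step removes the ester group.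

Step 7
Reactants: 1 but-1-yne
Product: 14 (E)-but-1-enylboronic acid, via alkenyldibromoborane 13 (not isolated)
Conditions: HBBr2·SMe2, CH2Cl2, 0 → 23 °C; then H2O/Et2O, 0 °C
Reagents that add atoms: dibromoborane–dimethyl sulfide, C[S+](C)[BH-](Br)Br; water, O
Why: Syn, anti-Markovnikov hydroboration of the terminal alkyne gives the E-alkenylborane, and hydrolysis of the two B–Br bonds gives the boronic acid.

Step 8
Reactants: 15 butanal; 14 (E)-but-1-enylboronic acid
Product: 17 (2S,3E)-2-ethylhex-3-en-1-ol, via aldehyde 16 (not isolated)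
Conditions: Cu(OAc)2 (30 mol%), (2R,5R)-5-benzyl-2-tert-butyl-3-methylimidazolidin-4-one·TFA (20 mol%), O2 (1 atm), 4 Å MS, EtOAc, 23 °C; then NaBH4, MeOH, 0 °C
Reagents that add atoms: none
Why: Oxidative α-alkenylation of an aldehyde by combined enamine and copper catalysis: the alkenyl group passes from boron to copper with retention of E geometry, the E-enamine attacks the trivalent alkenylcopper species on its Re face because the benzyl and tert-butyl groups of the catalyst cover the Si face, which sets the centre as S (C10 of the target, R there only through a change of CIP ranks), and immediate NaBH4 reduction prevents racemisation or conjugation.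

Step 9
Reactants: 17 (2S,3E)-2-ethylhex-3-en-1-ol
Product: 18 (3E,5S)-5-(iodomethyl)hept-3-ene
Conditions: I2, PPh3, imidazole, CH2Cl2, 0 °C
Reagents that add atoms: iodine, [I][I]
Why: Appel-type iodination is an SN2 displacement at the primary carbon, so the neighbouring stereocentre and the E-alkene are untouched.

Step 10
Reactants: 18 (3E,5S)-5-(iodomethyl)hept-3-ene; 12 2-[(3S,4S,6S)-6-[(E)-2-bromobut-1-enyl]-4,6-diethyl-1,2-dioxan-3-yl]acetic acid
Product: 22 2-[(3S,4S,6S)-4,6-diethyl-6-[(1E,4R,5E)-2,4-diethylocta-1,5-dienyl]-1,2-dioxan-3-yl]acetic acid, via alkyllithium 19 (not isolated), via alkylzinc chloride 20 (not isolated), via sodium carboxylate 21 (not isolated)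
Conditions: 18, t-BuLi (2.1 equiv), Et2O/pentane, −78 °C; ZnCl2 (THF), → 0 °C; separately 12, NaH (1.0 equiv), THF, 0 °C; combine, Pd(dppf)Cl2 (5 mol%), THF/NMP, 23–40 °C; 1 M HCl work-up
Reagents that add atoms: none
Why: Negishi sp2–sp3 coupling with retention at the alkenyl bromide gives 7E, the cold iodine–lithium exchange avoids radicals that could cause a 1,2-vinyl shift, alkylzinc reagents and dppf-ligated palladium spare dialkyl peroxides, the carboxylate cannot undergo β-elimination of the peroxide, and no stereocentre is touched.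

## Compound list
1 | but-1-yne | CCC#C | starting material
2 | (E)-2-bromo-1-iodobut-1-ene | CC/C(Br)=C\I | intermediate
3 | methyl bromoacetate | COC(=O)CBr | starting material
4 | bromo(2-methoxy-2-oxoethyl)zinc (Reformatsky reagent) | COC(=O)C[Zn]Br | intermediate
5 | methyl (E)-4-bromohex-3-enoate | COC(=O)C/C=C(/Br)CC | intermediate
6 | methyl (E)-4-ethyloct-3-en-5-ynoate | COC(=O)C/C=C(/C#CCC)CC | intermediate
7 | chlorobis(cyclopentadienyl)[(3E,5E)-5-ethyl-8-methoxy-8-oxoocta-3,5-dien-3-yl]zirconium | COC(=O)C/C=C(CC)/C=C(/[Zr](Cl)(C1C=CC=C1)C1C=CC=C1)CC | intermediate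
8 | chloro[(3E,5E)-5-ethyl-8-methoxy-8-oxoocta-3,5-dien-3-yl]zinc | COC(=O)C/C=C(CC)/C=C(/[Zn]Cl)CC | intermediate
9 | methyl (3E,5E,7E)-8-bromo-4,6-diethyldeca-3,5,7-trienoate | COC(=O)C/C=C(CC)/C=C(CC)/C=C(/Br)CC | intermediate
10 | methyl 2-[(3S*,6S*)-6-[(E)-2-bromobut-1-enyl]-4,6-diethyl-3,6-dihydro-1,2-dioxin-3-yl]acetate (racemic; 3S,6S enantiomer drawn) | Br/C(=C/[C@]1(CC)C=C(CC)[C@H](CC(=O)OC)OO1)CC | intermediate
11 | methyl 2-[(3S*,4S*,6S*)-6-[(E)-2-bromobut-1-enyl]-4,6-diethyl-1,2-dioxan-3-yl]acetate (racemic; 3S,4S,6S enantiomer drawn) | Br/C(=C/[C@]1(CC)C[C@H](CC)[C@H](CC(=O)OC)OO1)CC | intermediate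
12 | 2-[(3S,4S,6S)-6-[(E)-2-bromobut-1-enyl]-4,6-diethyl-1,2-dioxan-3-yl]acetic acid | Br/C(=C/[C@]1(CC)C[C@H](CC)[C@H](CC(=O)O)OO1)CC | intermediate
13 | dibromo[(E)-but-1-enyl]borane–dimethyl sulfide | CC/C=C/[B-](Br)(Br)[S+](C)C | intermediate
14 | (E)-but-1-enylboronic acid | CC/C=C/B(O)O | intermediate
15 | butanal | CCCC=O | starting material
16 | (2S,3E)-2-ethylhex-3-enal | CC/C=C/[C@H](CC)C=O | intermediate
17 | (2S,3E)-2-ethylhex-3-en-1-ol | CC/C=C/[C@H](CC)CO | intermediate
18 | (3E,5S)-5-(iodomethyl)hept-3-ene | CC/C=C/[C@H](CC)CI | intermediate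
19 | [(2S,3E)-2-ethylhex-3-enyl]lithium | CC/C=C/[C@H](CC)C[Li] | intermediate
20 | chloro[(2S,3E)-2-ethylhex-3-enyl]zinc | CC/C=C/[C@H](CC)C[Zn]Cl | intermediate
21 | sodium 2-[(3S,4S,6S)-6-[(E)-2-bromobut-1-enyl]-4,6-diethyl-1,2-dioxan-3-yl]acetate | Br/C(=C/[C@]1(CC)C[C@H](CC)[C@H](CC(=O)[O-])OO1)CC.[Na+] | intermediate
22 | 2-[(3S,4S,6S)-4,6-diethyl-6-[(1E,4R,5E)-2,4-diethylocta-1,5-dienyl]-1,2-dioxan-3-yl]acetic acid | CC/C=C/[C@H](CC)C/C(=C/[C@]1(CC)C[C@H](CC)[C@H](CC(=O)O)OO1)CC | target

## Step count and risks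
Total step count: 10. Longest linear sequence: 7 (steps 1–6 and 10).

**Step 5.**
- Risk: ene reactions at the ethyl groups may compete with the cycloaddition. Some O2 may add to the C5–C8 diene. The hindered trisubstituted ring alkene may be reduced slowly or with only moderate facial selectivity.
- Fallback: remove every other C=C from the cycloaddition substrate.
  - Setting out from 5, a Heck reaction with 2-ethylacrolein (Pd(OAc)2, Bu4NCl, NaHCO3, DMF) gives methyl (3E,5E)-4,6-diethyl-7-oxohepta-3,5-dienoate F1, which holds only one diene.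
  - Singlet oxygen gives racemic methyl 2-[(3S*,6S*)-4,6-diethyl-6-formyl-3,6-dihydro-1,2-dioxin-3-yl]acetate F2, and diimide gives racemic methyl 2-[(3S*,4S*,6S*)-4,6-diethyl-6-formyl-1,2-dioxan-3-yl]acetate F3.
  - Preformed Ph3P=CBr2 (from CBr4 and PPh3, 0 °C) gives racemic methyl 2-[(3S*,4S*,6S*)-6-(2,2-dibromoethenyl)-4,6-diethyl-1,2-dioxan-3-yl]acetate F4.
  - Lipase hydrolysis as in step 6 gives 2-[(3S,4S,6S)-6-(2,2-dibromoethenyl)-4,6-diethyl-1,2-dioxan-3-yl]acetic acid F5, and NaH gives sodium 2-[(3S,4S,6S)-6-(2,2-dibromoethenyl)-4,6-diethyl-1,2-dioxan-3-yl]acetate F6.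
  - Coupling with 20 under Pd(DPEphos)Cl2 replaces only the bromine trans to the ring. This gives sodium 2-[(3S,4S,6S)-6-[(1Z,4R,5E)-2-bromo-4-ethylocta-1,5-dienyl]-4,6-diethyl-1,2-dioxan-3-yl]acetate F7.
  - Et2Zn with Pd(PtBu3)2 in the same flask replaces the second bromine with retention. Acid work-up comes back to the route at 22.

**Step 6.**
- Risk: the enantioselectivity and its sense cannot be predicted for this acyl group, and the yield is at most half.
- Fallback: classical resolution instead of an enzyme.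
  - Setting out from 11, LiOH saponification and acidification give racemic 2-[(3S*,4S*,6S*)-6-[(E)-2-bromobut-1-enyl]-4,6-diethyl-1,2-dioxan-3-yl]acetic acid F8.
  - 1-Phenylethylamine as a single enantiomer gives diastereomeric salts, from which 1-phenylethylammonium 2-[(3S,4S,6S)-6-[(E)-2-bromobut-1-enyl]-4,6-diethyl-1,2-dioxan-3-yl]acetate F9 is crystallised. The amine enantiomer that gives the less soluble salt with the (3S,4S,6S)-acid is chosen by trial.
  - Dilute HCl comes back to the route at 12.

**Step 10.**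
- Risk: oxidative addition to the hindered alkenyl bromide may be slow. Zinc salts together with low-valent palladium could attack the O–O bond.
- Fallback: change from zinc to boron as the transmetalating metal.
  - Setting out from 19, B-methoxy-9-BBN gives lithium B-methoxy-B-[(2S,3E)-2-ethylhex-3-enyl]-9-boratabicyclo[3.3.1]nonane F10.
  - F10 is joined to 21 in a B-alkyl Suzuki–Miyaura coupling (Pd(dppf)Cl2, AsPh3, aqueous K3PO4, DMF, 23 °C).
  - Acidification comes back to the route at 22.

## Further compounds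
F1 | step 5 | methyl (3E,5E)-4,6-diethyl-7-oxohepta-3,5-dienoate | COC(=O)C/C=C(CC)/C=C(/C=O)CC
F2 | step 5 | methyl 2-[(3S*,6S*)-4,6-diethyl-6-formyl-3,6-dihydro-1,2-dioxin-3-yl]acetate (racemic; 3S,6S drawn) | O=C[C@]1(CC)C=C(CC)[C@H](CC(=O)OC)OO1
F3 | step 5 | methyl 2-[(3S*,4S*,6S*)-4,6-diethyl-6-formyl-1,2-dioxan-3-yl]acetate (racemic; 3S,4S,6S drawn) | O=C[C@]1(CC)C[C@H](CC)[C@H](CC(=O)OC)OO1
F4 | step 5 | methyl 2-[(3S*,4S*,6S*)-6-(2,2-dibromoethenyl)-4,6-diethyl-1,2-dioxan-3-yl]acetate (racemic; 3S,4S,6S drawn) | BrC(Br)=C[C@]1(CC)C[C@H](CC)[C@H](CC(=O)OC)OO1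
F5 | step 5 | 2-[(3S,4S,6S)-6-(2,2-dibromoethenyl)-4,6-diethyl-1,2-dioxan-3-yl]acetic acid | BrC(Br)=C[C@]1(CC)C[C@H](CC)[C@H](CC(=O)O)OO1
F6 | step 5 | sodium 2-[(3S,4S,6S)-6-(2,2-dibromoethenyl)-4,6-diethyl-1,2-dioxan-3-yl]acetate | BrC(Br)=C[C@]1(CC)C[C@H](CC)[C@H](CC(=O)[O-])OO1.[Na+]
F7 | step 5 | sodium 2-[(3S,4S,6S)-6-[(1Z,4R,5E)-2-bromo-4-ethylocta-1,5-dienyl]-4,6-diethyl-1,2-dioxan-3-yl]acetate | CC/C=C/[C@H](CC)C/C(Br)=C/[C@]1(CC)C[C@H](CC)[C@H](CC(=O)[O-])OO1.[Na+]
F8 | step 6 | 2-[(3S*,4S*,6S*)-6-[(E)-2-bromobut-1-enyl]-4,6-diethyl-1,2-dioxan-3-yl]acetic acid (racemic; 3S,4S,6S drawn) | Br/C(=C/[C@]1(CC)C[C@H](CC)[C@H](CC(=O)O)OO1)CC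
F9 | step 6 | 1-phenylethylammonium 2-[(3S,4S,6S)-6-[(E)-2-bromobut-1-enyl]-4,6-diethyl-1,2-dioxan-3-yl]acetate (amine stereocentre left unspecified in the SMILES) | Br/C(=C/[C@]1(CC)C[C@H](CC)[C@H](CC(=O)[O-])OO1)CC.CC([NH3+])c1ccccc1
F10 | step 10 | lithium B-methoxy-B-[(2S,3E)-2-ethylhex-3-enyl]-9-boratabicyclo[3.3.1]nonane | CC/C=C/[C@H](CC)C[B-]1(OC)C2CCCC1CCC2.[Li+]
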